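The 20-membered macrocycle is opened at the bond between ring A C-4 (the carbon para to the ether oxygen that joins rings A and B) and the neighbouring CH2 of the A–D ethano bridge. That CH2 is the terminal carbon of a vinyl group on ring D, and ring A C-4 is the halogen position of commercial 4-chloroguaiacol. The key step exploits this: one-pot hydroboration with 9-BBN and intramolecular B-alkyl Suzuki–Miyaura coupling closes the ring at the final oxidation level. The precursor is an open chain of four arenes: ring A chloride, both diaryl ethers, the B–C bibenzyl bridge and a ring D styrene, assembled by two Chan–Lam etherifications and one intermolecular B-alkyl Suzuki coupling.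

Key step: step 5

Remark: the target has no stereocentre. Ring A is the phenol ring etherified to ring B (C-1 O-aryl, C-2 OH, C-4 bridge carbon). Ring B is the meta-disubstituted ring, ring C the para-disubstituted ring, and ring D the second phenol ring (etherified to ring C). 9-BBN is numbered as reactant 7 because its boron skeleton is part of the non-isolated alkylboranes 8 and 11.

Step 1
Reactants: 1 4-chloro-2-methoxyphenol; 2 (3-ethenylphenyl)boronic acid
Product: 3 4-chloro-1-(3-ethenylphenoxy)-2-methoxybenzene
Conditions: Cu(OAc)2 (2 equiv), pyridine, 4 Å MS, CH2Cl2, dry air, rt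
Reagents that add atoms: none
Why: Chan–Lam oxidative O-arylation, in which the phenoxide and the aryl group from boron meet on copper and reductive elimination should give the diaryl ether at room temperature, leaving the C–Cl bond and the vinyl group untouched.

Step 2
Reactants: 4 3-hydroxy-4-methoxybenzaldehyde (isovanillin); 5 (4-bromophenyl)boronic acid
Product: 6 3-(4-bromophenoxy)-4-methoxybenzaldehyde
Conditions: Cu(OAc)2 (2 equiv), pyridine, 4 Å MS, CH2Cl2, dry air, rt
Reagents that add atoms: none
Why: Chan–Lam oxidative O-arylation of the isovanillin hydroxyl, to which the C–Br bond and the aldehyde are inert, so the bromide stays available for the next coupling.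

Step 3
Reactants: 3 4-chloro-1-(3-ethenylphenoxy)-2-methoxybenzene; 7 9-borabicyclo[3.3.1]nonane (9-BBN); 6 3-(4-bromophenoxy)-4-methoxybenzaldehyde
Product: 9 3-(4-{2-[3-(4-chloro-2-methoxyphenoxy)phenyl]ethyl}phenoxy)-4-methoxybenzaldehyde, via alkylborane 8 (not isolated)
Conditions: 3 (1.3 equiv), 7 (1.25 equiv), THF, 0 °C to rt; then 6 (1.0 equiv), PdCl2(dppf) (5 mol %), aq K3PO4, DMF, 50 °C
Reagents that add atoms: none
Why: Intermolecular B-alkyl Suzuki–Miyaura coupling, in which anti-Markovnikov hydroboration of the styrene gives a primary alkylborane that should couple at the C–Br bond of 6, while the electron-rich C–Cl bond is inert to this catalyst and the aldehyde is safe because 3 is in slight excess over 7 and no B–H remains.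

Step 4
Reactants: 9 3-(4-{2-[3-(4-chloro-2-methoxyphenoxy)phenyl]ethyl}phenoxy)-4-methoxybenzaldehyde
Product: 10 4-chloro-1-(3-{2-[4-(5-ethenyl-2-methoxyphenoxy)phenyl]ethyl}phenoxy)-2-methoxybenzene
Conditions: Ph3PCH3Br, KOt-Bu, THF, 0 °C to rt
Reagents that add atoms: methyltriphenylphosphonium bromide, C[P+](c1ccccc1)(c1ccccc1)c1ccccc1.[Br-]
Why: Wittig methylenation of the aryl aldehyde with the non-stabilised ylide should give the ring D styrene, the aryl chloride and the ethers being inert.

Step 5
Reactants: 10 4-chloro-1-(3-{2-[4-(5-ethenyl-2-methoxyphenoxy)phenyl]ethyl}phenoxy)-2-methoxybenzene; 7 9-borabicyclo[3.3.1]nonane (9-BBN)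
Product: 12 macrocyclic bis(bibenzyl) di-O-methyl ether (the target with both OH groups as OMe), via alkylborane 11 (not isolated)
Conditions: 7 (1.5 equiv), THF, rt; excess B–H quenched with H2O; then syringe-pump addition (12 h) to Pd(OAc)2 (10 mol %), SPhos (20 mol %), K3PO4·H2O, THF/H2O, 65 °C, about 2 mM
Reagents that add atoms: none
Why: 9-BBN adds to the ring D vinyl group with boron on the terminal carbon, zerovalent palladium ligated by SPhos inserts into the ring A C–Cl bond, the phosphate-activated primary alkylborane transmetalates and reductive elimination joins ring A C-4 to that CH2. The closest known reaction type is the intramolecular B-alkyl Suzuki–Miyaura macrocyclisation, together with B-alkyl-9-BBN couplings of electron-rich aryl chlorides under dialkylbiarylphosphine ligands. The 20-membered ring closes end-to-end by reductive elimination from a 21-membered palladacycle, so no small-ring geometric constraint applies. No stereocentre is formed. The step needs terminal (anti-Markovnikov) borylation, secured by the bulk of 9-BBN on a styrene, ring closure over oligomerisation, secured by syringe-pump addition at about 2 mM, and coupling over β-hydride elimination, secured by the bulky electron-rich ligand.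

Step 6
Reactants: 12 macrocyclic bis(bibenzyl) di-O-methyl ether
Product: 13 target macrocyclic bis(bibenzyl) diphenol (CNP0329842.0)
Conditions: BBr3 (6 equiv), CH2Cl2, −78 °C to rt; then H2O
Reagents that add atoms: none
Why: Lewis-acid O-demethylation by BBr3 should cleave both aryl methyl ethers, while the diaryl ethers and the two ethano bridges are inert.

Compound list
1 | 4-chloro-2-methoxyphenol (4-chloroguaiacol) | COc1cc(Cl)ccc1O | starting material
2 | (3-ethenylphenyl)boronic acid | OB(O)c1cccc(C=C)c1 | starting material
3 | 4-chloro-1-(3-ethenylphenoxy)-2-methoxybenzene | COc1cc(Cl)ccc1Oc1cccc(C=C)c1 | intermediate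
4 | 3-hydroxy-4-methoxybenzaldehyde (isovanillin) | COc1ccc(C=O)cc1O | starting material
5 | (4-bromophenyl)boronic acid | OB(O)c1ccc(Br)cc1 | starting material
6 | 3-(4-bromophenoxy)-4-methoxybenzaldehyde | COc1ccc(C=O)cc1Oc1ccc(Br)cc1 | intermediate
7 | 9-borabicyclo[3.3.1]nonane (9-BBN, used as its dimer or as a THF solution) | B1C2CCCC1CCC2 | starting material
8 | 9-{2-[3-(4-chloro-2-methoxyphenoxy)phenyl]ethyl}-9-borabicyclo[3.3.1]nonane | COc1cc(Cl)ccc1Oc1cccc(CCB2C3CCCC2CCC3)c1 | intermediate
9 | 3-(4-{2-[3-(4-chloro-2-methoxyphenoxy)phenyl]ethyl}phenoxy)-4-methoxybenzaldehyde | COc1cc(Cl)ccc1Oc1cccc(CCc2ccc(Oc3cc(C=O)ccc3OC)cc2)c1 | intermediate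
10 | 4-chloro-1-(3-{2-[4-(5-ethenyl-2-methoxyphenoxy)phenyl]ethyl}phenoxy)-2-methoxybenzene | COc1cc(Cl)ccc1Oc1cccc(CCc2ccc(Oc3cc(C=C)ccc3OC)cc2)c1 | intermediate
11 | 9-BBN adduct of 10, boron on the terminal carbon of the ring D side chain (ring D–CH2CH2–B) | COc1cc(Cl)ccc1Oc1cccc(CCc2ccc(Oc3cc(CCB4C5CCCC4CCC5)ccc3OC)cc2)c1 | intermediate
12 | macrocyclic bis(bibenzyl) di-O-methyl ether: 20-membered ring, ring A (OMe, O–ring B, CH2CH2 to ring D), ring B meta, ring C para, ring D (OMe, O–ring C) | COc1cc2ccc1Oc1cccc(c1)CCc1ccc(cc1)Oc1cc(ccc1OC)CC2 | intermediate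
13 | target macrocyclic bis(bibenzyl) diphenol (CNP0329842.0) | Oc1cc2ccc1Oc1cccc(c1)CCc1ccc(cc1)Oc1cc(ccc1O)CC2 | target

Total step count: 6. Longest linear sequence: 5 steps (step 1 or 2, then steps 3, 4, 5, 6).

Steps most likely to fail

Step 5. Ring closure may lose to intermolecular coupling, or oxidative addition into the electron-rich C–Cl bond may be slow enough that protodeboronation and β-hydride elimination of the alkylborane take over. The fallback sets out from 10 and uses no borane: an intramolecular Mizoroki–Heck macrocyclisation (Pd2(dba)3, P(t-Bu)3, Cs2CO3, dioxane, 110 °C, high dilution) should join ring A C-4 to the terminal vinyl carbon and give the macrocyclic (E)-stilbene di-O-methyl ether F1. Hydrogenation of the stilbene (H2, Pd/C, EtOAc, rt) should then return the route at 12.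

Step 3. The aldehyde may be reduced by residual B–H, or halide selectivity may be lost so that the alkylborane couples with its own C–Cl bond. The fallback sets out from 3 and 6 and avoids boron altogether: an intermolecular Mizoroki–Heck reaction (Pd(OAc)2, P(o-tol)3, NaOAc, DMA, 110 °C), under which the C–Cl bond is inert, should give the (E)-stilbene aldehyde F2. Diimide reduction of the stilbene (dipotassium azodicarboxylate, AcOH, MeOH/pyridine, rt), which touches neither the C–Cl bond nor the aldehyde, should return the route at 9.

Step 1. O-Arylation of the ortho-substituted phenol may be slow, so that protodeboronation, homocoupling and oxidation of the vinyl-bearing boronic acid consume the coupling partner. The fallback sets out from 1 and replaces the oxidative coupling by an Ullmann-type etherification with 3-bromobenzaldehyde (O=Cc1cccc(Br)c1; CuI, N,N-dimethylglycine, Cs2CO3, dioxane, 100 °C), which should give 3-(4-chloro-2-methoxyphenoxy)benzaldehyde F3. Wittig methylenation (Ph3PCH3Br, KOt-Bu, THF, 0 °C to rt) should then return the route at 3.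

Further compounds
F1 | step 5 | macrocyclic (E)-stilbene di-O-methyl ether (12 with an E double bond in the A–D bridge) | COc1ccc(/C=C/c2ccc3c(OC)c2)cc1Oc1ccc(CCc2cccc(O3)c2)cc1
F2 | step 3 | 3-(4-{(E)-2-[3-(4-chloro-2-methoxyphenoxy)phenyl]ethenyl}phenoxy)-4-methoxybenzaldehyde | COc1cc(Cl)ccc1Oc1cccc(/C=C/c2ccc(Oc3cc(C=O)ccc3OC)cc2)c1
F3 | step 1 | 3-(4-chloro-2-methoxyphenoxy)benzaldehyde | COc1cc(Cl)ccc1Oc1cccc(C=O)c1
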